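No constant of these flasks is given, but one can be read from Thursday's run, which has the same charge as the set-ups asked about.

| flask | Q | D | remark | time |
|---|---|---|---|---|
| Thursday's | 0.13 M | 0.143 M | run made earlier |  |
| Friday's | 0.13 M | 0.20 M | run made earlier |  |
| Sunday's | 0.13 M | 0.31 M | run made earlier |  |
| blue | 0.13 M | 0.143 M | everything together in a closed stirred flask, run for 8.0 min | 8.0 min |
| grey | 0.13 M (fed, over 4.00 min) | 0.143 M | a stirred flask in which Q is dosed at a steady rate over 4.00 min without added volume, worked up at 8.0 min | 8.0 min |
| amber | 0.13 M | 0.143 M (fed, over 4.00 min) | all but D at the start; D goes in evenly over 4.00 min, the run ends at 8.0 min | 8.0 min |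
| ochre | 0.13 M | 0.143 M | a single well-mixed tank run continuously and read at steady state, 8.0 min in it on average |  |

| run | time / min | L / % | Q / % |
|---|---|---|---|
| Thursday's | 0.250 | 51.4 | 47.9 |
| Thursday's | 0.667 | 50.6 | 46.2 |
| Thursday's | 1.33 | 48.8 | 46.7 |
| Thursday's | 2.00 | 47.0 | 46.2 |
| Thursday's | 3.00 | 43.9 | 45.5 |
| Thursday's | 4.00 | 40.8 | 43.2 |
| Thursday's | 5.00 | 39.4 | 43.6 |
| Friday's | 0.250 | 59.5 | 39.0 |
| Friday's | 0.667 | 58.7 | 38.3 |
| Friday's | 1.33 | 56.4 | 38.2 |
| Friday's | 2.00 | 53.0 | 36.8 |
| Friday's | 3.00 | 50.6 | 36.5 |
| Friday's | 4.00 | 48.6 | 34.5 |
| Friday's | 5.00 | 45.7 | 33.7 |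
| Sunday's | 0.250 | 70.3 | 29.2 |
| Sunday's | 0.667 | 67.6 | 27.4 |
| Sunday's | 1.33 | 64.2 | 27.9 |
| Sunday's | 2.00 | 62.5 | 28.0 |
| Sunday's | 3.00 | 58.5 | 26.8 |
| Sunday's | 4.00 | 54.8 | 24.3 |
| Sunday's | 5.00 | 51.3 | 24.1 |

(scatter of a reading: 0.5 percentage points)

- percent here means Q units held: one G counts as two
- the stated concentrations are those of everything mixed, before any reaction; amounts are the same in each set-up
- the earlier runs were read with a standard deviation of 0.5 percentage points
- what may be going on: Q + D <-> L + E; L <-> Z; 2 Q -> G
- the feed brings no volume worth counting
- the earlier runs were made in a closed, stirred flask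

* the set-up with the highest amount of L at the outlet or at the end, in percent of the Q put in ("none" if the first two lie within 2 percentage points) (blue / grey / amber / ochre / none)
* amount of L at the outlet or at the end, in percent of the Q put in, blue
* amount of L at the outlet or at the end, in percent of the Q put in, grey
* amount of L at the outlet or at the end, in percent of the Q put in, amber
* amount of L at the outlet or at the end, in percent of the Q put in, ochre

Two chemists dispute what becomes of the links L that the end groups Q and D form. The first points to Thursday's first reading: L and Q together hold 99.3% of the Q charged, which she reads as a fast equilibrium. Since the set-ups share one charge, she expects each to end near 51.4%, whatever the order of addition.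

The second points to Thursday's last reading, where L has fallen to 39.4%. He works with the fraction of L left and defines a pseudo-first-order constant a, the logarithm of the ratio of the first L reading to the last, divided by the time between them, 0.0560 min⁻¹. Its time 17.9 min is far longer than the first reading, so he treats the equilibrium and the loss as separate events. He takes the fraction of L left after a time t as exp(-at).

In blue, counted from the first reading, that fraction is 0.648, which gives 33.3%. In grey and amber the fed end group enters on average 2.00 min later, so he reckons a fraction of 0.725 and L of 37.3% in both. For the ochre tank he takes the fraction left as one over one plus a times the mean stay, 0.691, which gives 35.5%. His top two, grey and amber, lie within 2 percentage points, so he answers "none". He grants her the early readings of Thursday's run, at times far below 17.9 min, where L still stands at 50.6% after 0.667 min.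

The forecast gave 33.4% for blue, 36.2% for grey, 36% for amber and 35.9% for ochre, with none as best, saying “slow dosing delays L formation”, and its grey lies 1.1 points under his.

The flask gives 33.5% in blue, 36.4% in grey, 36.3% in amber and 36.3% in ochre, so the best is none.

    Q + D ⇌ L + E (K = 1.00, k = 1.92 M⁻¹ s⁻¹)
    L ⇌ Z (K = 6.60, k = 0.00139 s⁻¹)
    2 Q → G (k = 1.95 × 10⁻⁵ M⁻¹ s⁻¹)

In blue at 8.00 min, L is made, net, at a third of the rate at which it is used up, a ratio of 0.326. Blue's fraction left, its final L over Thursday's first reading, comes to 0.652. For Friday's charge, the same fraction 0.648 applied to its first reading gives 38.6% at 8.0 min, and that charge, run on to that time, holds 38.4%.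

The runs are calculated for an exercise, noise included.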